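## The problem

The target is a linear diarylheptanoid. A C1–C7 chain carries the catechol ring A on C1, the 4-hydroxyphenyl ring B on C7, an E double bond C6=C7 conjugated to ring B, and one stereocenter, C3 (R), which bears the acetate. No ring has to be closed; the questions are where to join the chain and how to set C3. C3 sits between C2H2–C1H2 and C4H2–C5H2, and the two arms first differ three atoms away from C3 (aryl carbon against C6=C7). A reagent that must tell the faces of a C3 carbonyl apart by the size of its neighbours therefore has almost nothing to hold on to. There is no second stereocenter to relay control, so C3 must come from a reagent or from the chiral pool. Once C6=C7 is in place, hydrogenation and hydrogenolysis are excluded, and the 4-hydroxystyrene is acid-sensitive (quinone methide formation). The catechol is air-sensitive as its anion, and the single alkyl acetate must go on O3 in the presence of three phenols and survive their unmasking.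

The feature used: C3 is an unbranched CH(O) between two methylene groups (C2 and C4). It can be taken as the OCH2 carbon of a 3-(ring A)propan-1-ol into which the C4–C7 arm has been inserted from boron. The two enantiotopic hydrogens on that carbon can be told apart by a chiral base at C3 itself, however alike the remote arms are.

## Retrosynthesis

Target 17 is traced to tris-silyl ether acetate 16 and then to alcohol 15 (three O–Si bonds and the O3–acyl bond cut). Triisopropylsilyl is chosen for all three phenols because aryl TIPS ethers should survive sBuLi at −78 °C, warm aqueous phosphate and alkaline peroxide, yet fall to buffered fluoride, which harms neither the alkyl acetate nor the styrene. Acetylation before desilylation makes the position of the acetate unambiguous.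

Alcohol 15 is cut at C3–C4 and at C3–O, giving carbamate 6 (ring A, C1–C3) and homoallylic pinacol boronate 11 (C4–C7, ring B, finished E-styrene). Forward, 6 is deprotonated enantioselectively to lithiated carbamate 12, which takes up 11 to give boronate complex 13. A stereospecific 1,2-shift of C4 from boron to C3 gives secondary boronate 14, and oxidation gives 15. This one operation joins the halves and sets the only stereocenter from two achiral fragments. The mirror cut at C2–C3 (carbamate on the ring B arm) would bring the styrene and its allylic C5 hydrogens into the sBuLi step. Cuts at C4–C5 or C6=C7 leave the C3 problem unsolved.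

Boronate 11 is cut at C6=C7 into styrene 9 and commercial butenyl boronate 10 (cross-metathesis). The alkene geometry is thus settled on a small achiral fragment, before the union. Styrene 9 comes from aldehyde 8 by methylenation, and 8 from 4-hydroxybenzaldehyde 7.

Carbamate 6 is cut at the C1–aryl bond into aryl bromide 2 and allyl carbamate 4, joined through alkylborane 5 by a B-alkyl Suzuki coupling. The carbamate is thus in place from the start and no ester reduction next to silyl ethers is needed. Bromide 2 comes from 4-bromocatechol 1, and 4 from allyl alcohol 3.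

## Roads not taken

Alternative 1: (the most obvious) set C3 by enantioselective reduction of the protected ketone A1, which ordinary carbonyl chemistry (aldol condensation and conjugate reduction, or a Weinreb amide acylation) would deliver quickly. The reduction must distinguish CH2CH2–aryl from CH2CH2CH=CH–aryl, two unbranched arms of nearly equal size that differ only beyond the third atom. Oxazaborolidine or transfer-hydrogenation catalysts have no structural handle there, and an enzyme would need screening. The chosen plan selects between two hydrogens on one carbon, so arm similarity is irrelevant.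

Alternative 2: cut C3–C4 with the opposite polarity and catalytically, by nickel-catalysed reductive coupling of aldehyde A2 with aryl diene A3 (Ni(cod)2, chiral ligand, Et3B or a silane). In one step this would give 15 with the C3–C4 bond, the stereocenter and the E-styrene. It is not chosen because nothing in the substrates secures which diene terminus bonds to the carbonyl, where the hydride ends up (the 5-ene homoallylic isomer is the other outcome), or the facial selection on an unbranched enolisable aldehyde. A2 and A3 also need as many steps as 6 and 11.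

Alternative 3: differentiate the arms temporarily by a carbonyl at C6. Keto ester A4 would undergo ester-directed asymmetric hydrogenation with a RuCl2(BINAP)-type catalyst to give lactone A5. Half-reduction with i-Bu2AlH and benzylidene olefination would then form C6=C7. The stereocenter would be set well, but a semi-stabilised benzylic ylide should give E/Z mixtures on the most advanced intermediate. A4 also needs its own C–C bond-forming sequence, and the route is longer and fully linear.

Key step: step 7

Assumption: C3 is read from the SMILES as R (O > C2 arm toward ring A > C4 arm toward the alkene > H); (+)-sparteine, boronate 10 and 4-bromocatechol are taken as purchasable.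

## Route

Step 1
Reactants: 1 4-bromobenzene-1,2-diol (4-bromocatechol)
Product: 2 4-bromo-1,2-bis(triisopropylsilyloxy)benzene
Conditions: TIPSCl (2.4 equiv), imidazole, DMF, rt → 45 °C
Reagents that add atoms: chlorotriisopropylsilane, CC(C)[Si](Cl)(C(C)C)C(C)C
Why: Imidazole-promoted silylation of both phenols; aryl TIPS ethers are chosen to tolerate the organolithium, the aqueous base and the peroxide used later while remaining fluoride-labile.

Step 2
Reactants: 3 prop-2-en-1-ol (allyl alcohol)
Product: 4 allyl N,N-diisopropylcarbamate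
Conditions: iPr2NCOCl, Et3N, CH2Cl2, reflux
Reagents that add atoms: N,N-diisopropylcarbamoyl chloride, CC(C)N(C(C)C)C(Cl)=O
Why: O-Carbamoylation of a primary alcohol; the hindered carbamate is the directing and leaving group needed for the Hoppe lithiation in step 7.

Step 3
Reactants: 4 allyl N,N-diisopropylcarbamate; 2 4-bromo-1,2-bis(triisopropylsilyloxy)benzene
Product: 6 3-[3,4-bis(triisopropylsilyloxy)phenyl]propyl N,N-diisopropylcarbamate, via alkylborane 5 (not isolated)
Conditions: 9-BBN-H, THF, 0 °C → rt; then 2, PdCl2(dppf) (cat.), K3PO4 (aq), THF/DMF, 60 °C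
Reagents that add atoms: none
Why: Anti-Markovnikov hydroboration puts boron on the terminal carbon (γ to oxygen, so no β-elimination), and B-alkyl Suzuki–Miyaura coupling with 2 forms the C1–aryl bond; the carbamate is inert to both operations.

Step 4
Reactants: 7 4-hydroxybenzaldehyde
Product: 8 4-(triisopropylsilyloxy)benzaldehyde
Conditions: TIPSCl, imidazole, DMF, rt
Reagents that add atoms: chlorotriisopropylsilane, CC(C)[Si](Cl)(C(C)C)C(C)C
Why: Standard phenol silylation; the same protecting group as on ring A allows a single deprotection at the end.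

Step 5
Reactants: 8 4-(triisopropylsilyloxy)benzaldehyde
Product: 9 triisopropyl(4-vinylphenoxy)silane
Conditions: Ph3PCH3Br, KOtBu, THF, 0 °C → rt
Reagents that add atoms: methyltriphenylphosphonium bromide, C[P+](c1ccccc1)(c1ccccc1)c1ccccc1.[Br-]
Why: Wittig methylenation of a non-enolisable aromatic aldehyde; the aryl silyl ether tolerates the preformed ylide.

Step 6
Reactants: 9 triisopropyl(4-vinylphenoxy)silane (2.5 equiv); 10 2-(but-3-en-1-yl)-4,4,5,5-tetramethyl-1,3,2-dioxaborolane
Product: 11 2-[(3E)-4-[4-(triisopropylsilyloxy)phenyl]but-3-en-1-yl]-4,4,5,5-tetramethyl-1,3,2-dioxaborolane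
Conditions: second-generation Grubbs catalyst RuCl2(H2IMes)(PCy3)(=CHPh) (3 mol%), CH2Cl2, 40 °C
Reagents that add atoms: none
Why: Olefin cross-metathesis of a styrene with an unhindered terminal alkene; the conjugated 1,2-disubstituted styrene should form as the E isomer under thermodynamic control, excess 9 suppresses the homodimer of 10, and the pinacol boronate is inert to the ruthenium carbene.

Step 7
Reactants: 6 3-[3,4-bis(triisopropylsilyloxy)phenyl]propyl N,N-diisopropylcarbamate (1.3 equiv); 11 2-[(3E)-4-[4-(triisopropylsilyloxy)phenyl]but-3-en-1-yl]-4,4,5,5-tetramethyl-1,3,2-dioxaborolane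
Product: 15 (3R,6E)-1-[3,4-bis(triisopropylsilyloxy)phenyl]-7-[4-(triisopropylsilyloxy)phenyl]hept-6-en-3-ol, via lithiated carbamate 12 (not isolated), via boronate complex 13 (not isolated), via secondary boronic ester 14 (not isolated)
Conditions: sBuLi (1.25 equiv), (+)-sparteine, Et2O, −78 °C, 5 h; 11, −78 °C, 1 h; MgBr2·OEt2, −78 °C → reflux, 16 h; then 2 M NaOH, 30% H2O2, THF, 0 °C → rt
Reagents that add atoms: hydrogen peroxide, OO
Why: This is a Hoppe lithiation followed by lithiation–borylation–oxidation, whose closest precedent is the same sequence on 3-phenylpropyl N,N-diisopropylcarbamate with primary alkyl pinacol boronates. The carbamate carbonyl binds sBuLi·(+)-sparteine and directs removal of the pro-R hydrogen of the OCH2 group (C3), giving the α-lithiated carbamate 12 (R), configurationally stable at −78 °C. Boronate 11 is attacked at boron with retention at C3 to give the tetracoordinate complex 13. On warming with MgBr2 the C4 alkyl group migrates from boron to C3 antiperiplanar to the departing carbamate (1,2-metallate rearrangement with inversion at C3), forming the C3–C4 bond and secondary boronate 14. Alkaline H2O2 replaces boron by oxygen with retention, so 15 is R. No ring is closed; the only new stereocenter is controlled by the diamine alone (the (−)-enantiomer would give the S series) and not by the two nearly identical arms. The selectivities needed are deprotonation at C3 rather than at benzylic C1 or on ring A (secured by proximity to the carbamate) and inertness of the styrene and its allylic C5 hydrogens (secured because sBuLi is used in deficit to 6 and is consumed before 11 is added).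

Step 8
Reactants: 15 (3R,6E)-1-[3,4-bis(triisopropylsilyloxy)phenyl]-7-[4-(triisopropylsilyloxy)phenyl]hept-6-en-3-ol
Product: 16 (3R,6E)-1-[3,4-bis(triisopropylsilyloxy)phenyl]-7-[4-(triisopropylsilyloxy)phenyl]hept-6-en-3-yl acetate
Conditions: Ac2O, Et3N, DMAP (cat.), CH2Cl2, 0 °C → rt
Reagents that add atoms: acetic anhydride, CC(=O)OC(C)=O
Why: DMAP-catalysed acylation of the only free hydroxyl; with all phenols silylated the acetate can only go onto O3, and the C3–O bond is not broken, so the configuration is kept.

Step 9
Reactants: 16 (3R,6E)-1-[3,4-bis(triisopropylsilyloxy)phenyl]-7-[4-(triisopropylsilyloxy)phenyl]hept-6-en-3-yl acetate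
Product: 17 (3R,6E)-1-(3,4-dihydroxyphenyl)-7-(4-hydroxyphenyl)hept-6-en-3-yl acetate
Conditions: Bu4NF, AcOH (1:1, 3.5 equiv), THF, 0 °C → rt, argon
Reagents that add atoms: none
Why: Fluoride cleaves the three aryl silyl ethers (phenoxides are good leaving groups at silicon); acetic acid protonates each phenoxide as it forms, so the alkyl acetate is neither cleaved nor transferred, the catechol is not held as an oxidisable anion, and no acid strong enough to protonate the 4-hydroxystyrene is present.

## Compound list

1 | 4-bromobenzene-1,2-diol | Oc1ccc(Br)cc1O | starting material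
2 | 4-bromo-1,2-bis(triisopropylsilyloxy)benzene | Brc1ccc(O[Si](C(C)C)(C(C)C)C(C)C)c(O[Si](C(C)C)(C(C)C)C(C)C)c1 | intermediate
3 | prop-2-en-1-ol | C=CCO | starting material
4 | allyl N,N-diisopropylcarbamate | C=CCOC(=O)N(C(C)C)C(C)C | intermediate
5 | 3-(9-borabicyclo[3.3.1]nonan-9-yl)propyl N,N-diisopropylcarbamate | CC(C)N(C(C)C)C(=O)OCCCB1C2CCCC1CCC2 | intermediate (not isolated)
6 | 3-[3,4-bis(triisopropylsilyloxy)phenyl]propyl N,N-diisopropylcarbamate | CC(C)N(C(C)C)C(=O)OCCCc1ccc(O[Si](C(C)C)(C(C)C)C(C)C)c(O[Si](C(C)C)(C(C)C)C(C)C)c1 | intermediate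
7 | 4-hydroxybenzaldehyde | O=Cc1ccc(O)cc1 | starting material
8 | 4-(triisopropylsilyloxy)benzaldehyde | O=Cc1ccc(O[Si](C(C)C)(C(C)C)C(C)C)cc1 | intermediate
9 | triisopropyl(4-vinylphenoxy)silane | C=Cc1ccc(O[Si](C(C)C)(C(C)C)C(C)C)cc1 | intermediate
10 | 2-(but-3-en-1-yl)-4,4,5,5-tetramethyl-1,3,2-dioxaborolane | C=CCCB1OC(C)(C)C(C)(C)O1 | starting material
11 | 2-[(3E)-4-[4-(triisopropylsilyloxy)phenyl]but-3-en-1-yl]-4,4,5,5-tetramethyl-1,3,2-dioxaborolane | CC1(C)OB(CC/C=C/c2ccc(O[Si](C(C)C)(C(C)C)C(C)C)cc2)OC1(C)C | intermediate
12 | (R)-1-lithio-3-[3,4-bis(triisopropylsilyloxy)phenyl]propyl N,N-diisopropylcarbamate, as its (+)-sparteine complex | [Li][C@@H](OC(=O)N(C(C)C)C(C)C)CCc1ccc(O[Si](C(C)C)(C(C)C)C(C)C)c(O[Si](C(C)C)(C(C)C)C(C)C)c1 | intermediate (not isolated)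
13 | lithium boronate complex of 12 with 11 (boron bound to C3 with retention, carbamate still on C3) | [Li+].CC1(C)O[B-](CC/C=C/c2ccc(O[Si](C(C)C)(C(C)C)C(C)C)cc2)([C@@H](OC(=O)N(C(C)C)C(C)C)CCc2ccc(O[Si](C(C)C)(C(C)C)C(C)C)c(O[Si](C(C)C)(C(C)C)C(C)C)c2)OC1(C)C | intermediate (not isolated)
14 | 2-[(3R,6E)-1-[3,4-bis(triisopropylsilyloxy)phenyl]-7-[4-(triisopropylsilyloxy)phenyl]hept-6-en-3-yl]-4,4,5,5-tetramethyl-1,3,2-dioxaborolane | CC1(C)OB([C@H](CC/C=C/c2ccc(O[Si](C(C)C)(C(C)C)C(C)C)cc2)CCc2ccc(O[Si](C(C)C)(C(C)C)C(C)C)c(O[Si](C(C)C)(C(C)C)C(C)C)c2)OC1(C)C | intermediate (not isolated)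
15 | (3R,6E)-1-[3,4-bis(triisopropylsilyloxy)phenyl]-7-[4-(triisopropylsilyloxy)phenyl]hept-6-en-3-ol | O[C@H](CC/C=C/c1ccc(O[Si](C(C)C)(C(C)C)C(C)C)cc1)CCc1ccc(O[Si](C(C)C)(C(C)C)C(C)C)c(O[Si](C(C)C)(C(C)C)C(C)C)c1 | intermediate
16 | (3R,6E)-1-[3,4-bis(triisopropylsilyloxy)phenyl]-7-[4-(triisopropylsilyloxy)phenyl]hept-6-en-3-yl acetate | CC(=O)O[C@H](CC/C=C/c1ccc(O[Si](C(C)C)(C(C)C)C(C)C)cc1)CCc1ccc(O[Si](C(C)C)(C(C)C)C(C)C)c(O[Si](C(C)C)(C(C)C)C(C)C)c1 | intermediate
17 | (3R,6E)-1-(3,4-dihydroxyphenyl)-7-(4-hydroxyphenyl)hept-6-en-3-yl acetate | CC(=O)O[C@H](CC/C=C/c1ccc(O)cc1)CCc1ccc(O)c(O)c1 | target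

## Step count and risks

Total: 9 steps. Longest linear sequence: 6 steps (4, 5, 6, 7, 8, 9, from 4-hydroxybenzaldehyde).

**Step 7 (key step).** The most likely failure is a sluggish 1,2-migration of the pinacol boronate complex, with reversal of boronate formation and partial racemisation of the lithiated carbamate on warming; organolithium addition to the styrene is a lesser risk. The fallback sets C3 from a resolved terminal epoxide instead, and sets out from 2.
- Kumada coupling of 2 with but-3-enylmagnesium bromide and PdCl2(dppf) gives 4-(but-3-en-1-yl)-1,2-bis(triisopropylsilyloxy)benzene F1.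
- mCPBA (NaHCO3, CH2Cl2) gives racemic 2-{2-[3,4-bis(triisopropylsilyloxy)phenyl]ethyl}oxirane F2.
- Hydrolytic kinetic resolution with (S,S)-(salen)Co(OAc) and 0.55 equiv of water should leave (S)-2-{2-[3,4-bis(triisopropylsilyloxy)phenyl]ethyl}oxirane F3. The catalyst enantiomer is chosen by analogy with simple alkyl oxiranes and would be confirmed on the first run.
- CuI-catalysed opening at the terminal carbon with allylmagnesium bromide gives (3R)-1-[3,4-bis(triisopropylsilyloxy)phenyl]hept-6-en-3-ol F4.
- Cross-metathesis of F4 with excess 9 (RuCl2(H2IMes)(PCy3)(=CHPh)) comes back to the route at 15.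

**Step 6.** Homodimerisation of either partner, incomplete E-selectivity, or ruthenium hydride-induced migration of the double bond toward boron may erode the yield and purity of 11. The fallback replaces metathesis by a Heck arylation and sets out from 10. (4-Iodophenoxy)triisopropylsilane F5 (from 4-iodophenol, TIPSCl, imidazole) is coupled with 10 using Pd(OAc)2, Bu4NCl and NaHCO3 in DMF at 60 °C. β-Hydride elimination toward the conjugated E-styrene is favoured, and the route is rejoined at 11.

**Step 3.** Loss of an aryl silyl ether in the warm aqueous phosphate, or protodeboronation and reduction of the aryl bromide in place of coupling, may occur. The fallback forms the C1–aryl bond with the polarity reversed and sets out from 2. Bromine–lithium exchange (n-BuLi, THF, −78 °C) and opening of oxetane in the presence of BF3·OEt2 gives 3-[3,4-bis(triisopropylsilyloxy)phenyl]propan-1-ol F6. Carbamoylation with iPr2NCOCl/Et3N returns to 6.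

**Step 9.** Cleavage of the hindered silyl ethers may be incomplete under buffered fluoride. If the medium turns basic, acetyl loss or transfer and oxidation of the catecholate may follow. The fallback unmasks first and differentiates the esters afterwards, setting out from 15.
- Unbuffered Bu4NF gives (3R,6E)-4-[3-hydroxy-7-(4-hydroxyphenyl)hept-6-en-1-yl]benzene-1,2-diol F7.
- Ac2O/pyridine gives the tetraacetate (3R,6E)-1-(3,4-diacetoxyphenyl)-7-(4-acetoxyphenyl)hept-6-en-3-yl acetate F8.
- Methanolysis with NH4OAc in aqueous MeOH at rt removes only the three aryl acetates, which are far better acyl donors than the secondary alkyl ester, and arrives at 17.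

## Further compounds

F1 | step 7 | 4-(but-3-en-1-yl)-1,2-bis(triisopropylsilyloxy)benzene | C=CCCc1ccc(O[Si](C(C)C)(C(C)C)C(C)C)c(O[Si](C(C)C)(C(C)C)C(C)C)c1
F2 | step 7 | racemic 2-{2-[3,4-bis(triisopropylsilyloxy)phenyl]ethyl}oxirane | C1OC1CCc1ccc(O[Si](C(C)C)(C(C)C)C(C)C)c(O[Si](C(C)C)(C(C)C)C(C)C)c1
F3 | step 7 | (S)-2-{2-[3,4-bis(triisopropylsilyloxy)phenyl]ethyl}oxirane | C1O[C@H]1CCc1ccc(O[Si](C(C)C)(C(C)C)C(C)C)c(O[Si](C(C)C)(C(C)C)C(C)C)c1
F4 | step 7 | (3R)-1-[3,4-bis(triisopropylsilyloxy)phenyl]hept-6-en-3-ol | O[C@H](CCC=C)CCc1ccc(O[Si](C(C)C)(C(C)C)C(C)C)c(O[Si](C(C)C)(C(C)C)C(C)C)c1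
F5 | step 6 | (4-iodophenoxy)triisopropylsilane | CC(C)[Si](Oc1ccc(I)cc1)(C(C)C)C(C)C
F6 | step 3 | 3-[3,4-bis(triisopropylsilyloxy)phenyl]propan-1-ol | OCCCc1ccc(O[Si](C(C)C)(C(C)C)C(C)C)c(O[Si](C(C)C)(C(C)C)C(C)C)c1
F7 | step 9 | (3R,6E)-4-[3-hydroxy-7-(4-hydroxyphenyl)hept-6-en-1-yl]benzene-1,2-diol | O[C@H](CC/C=C/c1ccc(O)cc1)CCc1ccc(O)c(O)c1
F8 | step 9 | (3R,6E)-1-(3,4-diacetoxyphenyl)-7-(4-acetoxyphenyl)hept-6-en-3-yl acetate | CC(=O)O[C@H](CC/C=C/c1ccc(OC(C)=O)cc1)CCc1ccc(OC(C)=O)c(OC(C)=O)c1
A1 | alternative 1 | (6E)-1-[3,4-bis(triisopropylsilyloxy)phenyl]-7-[4-(triisopropylsilyloxy)phenyl]hept-6-en-3-one | O=C(CCc1ccc(O[Si](C(C)C)(C(C)C)C(C)C)c(O[Si](C(C)C)(C(C)C)C(C)C)c1)CC/C=C/c1ccc(O[Si](C(C)C)(C(C)C)C(C)C)cc1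
A2 | alternative 2 | 3-[3,4-bis(triisopropylsilyloxy)phenyl]propanal | O=CCCc1ccc(O[Si](C(C)C)(C(C)C)C(C)C)c(O[Si](C(C)C)(C(C)C)C(C)C)c1
A3 | alternative 2 | (E)-[4-(buta-1,3-dien-1-yl)phenoxy]triisopropylsilane | C=C/C=C/c1ccc(O[Si](C(C)C)(C(C)C)C(C)C)cc1
A4 | alternative 3 | ethyl 6-[3,4-bis(triisopropylsilyloxy)phenyl]-4-oxohexanoate | CCOC(=O)CCC(=O)CCc1ccc(O[Si](C(C)C)(C(C)C)C(C)C)c(O[Si](C(C)C)(C(C)C)C(C)C)c1
A5 | alternative 3 | (S)-5-{2-[3,4-bis(triisopropylsilyloxy)phenyl]ethyl}dihydrofuran-2(3H)-one | O=C1CC[C@H](CCc2ccc(O[Si](C(C)C)(C(C)C)C(C)C)c(O[Si](C(C)C)(C(C)C)C(C)C)c2)O1
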